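Everything rests on making the aryl ring C1'–C6' last, from open-chain carbons, instead of differentiating the two oxygens of a ready-made resorcinol. That ring is 1,2,3,4-tetrasubstituted: benzofuran C2 on C1', the pyran oxygen on C2', the five-carbon unit on C3', the free hydroxyl on C4'. One photochemical operation turns a diazoketone into a vinylketene, joins it to a siloxyalkyne and, by way of a strained cyclobutenone, forges C5'–C6', C4'–C5', C2'–C3' and C1'–C2'; O2' is born as a free phenol, O4' as a silyl ether, prenyl between them. The precursor is an (E)-enone diazoketone hung on C2 of a 5-prenyl-6-silyloxybenzofuran. Oxidative pyran closure and desilylation finish.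

Key step: step 11

Remark on stereochemistry: kanzonol V has no stereocentre and is achiral, so there is no enantiomer to select. The only stereo-element handled is the E alkene of the enone and the diazoketone, and it ends inside the new benzene ring.

Locants and abbreviations: C1' is the aryl carbon bonded to benzofuran C2, followed by C2' (pyran O), C3' (pyran C), C4' (free OH), C5' and C6'. Prenyl = 3-methylbut-2-en-1-yl. TIPS = triisopropylsilyl.

Step 1
Reactants: 1 5-bromo-2-hydroxy-4-methoxybenzaldehyde; 2 ethyl bromoacetate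
Product: 4 ethyl 5-bromo-6-methoxy-1-benzofuran-2-carboxylate, via aryloxyacetate 3 (not isolated)
Conditions: K2CO3, DMF, rt → 100 °C
Reagents that add atoms: none
Why: Phenoxide O-alkylation followed by intramolecular aldol condensation onto the ortho aldehyde (Rap–Stoermer-type benzofuran synthesis) is routine for salicylaldehydes; the bromine already marks C5, so no unselective C-prenylation of a resorcinol is needed, and a base-stable methyl ether is carried here because an aryl silyl ether para to the aldehyde could be lost in hot carbonate.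

Step 2
Reactants: 4 ethyl 5-bromo-6-methoxy-1-benzofuran-2-carboxylate
Product: 5 ethyl 5-bromo-6-hydroxy-1-benzofuran-2-carboxylate
Conditions: BBr3, CH2Cl2, −78 → 0 °C; then H2O
Reagents that add atoms: none
Why: Lewis-acid cleavage of the aryl methyl ether with BBr3 is placed before any acid-sensitive prenyl group is present, and at low temperature it should spare the conjugated ethyl ester and the aryl bromide.

Step 3
Reactants: 5 ethyl 5-bromo-6-hydroxy-1-benzofuran-2-carboxylate
Product: 6 ethyl 5-bromo-6-(TIPS-oxy)-1-benzofuran-2-carboxylate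
Conditions: TIPSCl, imidazole, DMF, rt
Reagents that add atoms: chlorotriisopropylsilane, CC(C)[Si](Cl)(C(C)C)C(C)C
Why: This is a standard imidazole-promoted phenol silylation, and TIPS is chosen because it should resist DIBAL-H, LiHMDS, light, heat and DDQ and fall together with the O4' silyl group in the last step.

Step 4
Reactants: 6 ethyl 5-bromo-6-(TIPS-oxy)-1-benzofuran-2-carboxylate; 7 tributyl(3-methylbut-2-en-1-yl)stannane
Product: 8 ethyl 5-prenyl-6-(TIPS-oxy)-1-benzofuran-2-carboxylate
Conditions: Pd(PPh3)4 (5 mol %), DMF, 100 °C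
Reagents that add atoms: none
Why: Stille allyl–aryl coupling under neutral conditions replaces the C5 bromine with full positional control, and reductive elimination from the prenyl–palladium species at its unhindered CH2 terminus should give the linear prenyl arene without touching the ester or the silyl ether.

Step 5
Reactants: 8 ethyl 5-prenyl-6-(TIPS-oxy)-1-benzofuran-2-carboxylate
Product: 9 [5-prenyl-6-(TIPS-oxy)-1-benzofuran-2-yl]methanol
Conditions: DIBAL-H (2.5 equiv), CH2Cl2, −78 → 0 °C; aq. Rochelle salt
Reagents that add atoms: none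
Why: Full hydride reduction of the conjugated ester to the primary alcohol is more dependable than stopping at the aldehyde, and the silyl ether, alkene and furan are inert to DIBAL-H.

Step 6
Reactants: 9 [5-prenyl-6-(TIPS-oxy)-1-benzofuran-2-yl]methanol; 10 1-(triphenyl-λ5-phosphanylidene)propan-2-one
Product: 12 (E)-4-[5-prenyl-6-(TIPS-oxy)-1-benzofuran-2-yl]but-3-en-2-one, via benzofuran-2-carbaldehyde 11 (not isolated)
Conditions: MnO2 (10 equiv), toluene, 80 °C
Reagents that add atoms: none
Why: In this tandem MnO2 oxidation–Wittig olefination the benzylic-type alcohol is oxidised and the aldehyde is trapped as it forms by the stabilised ylide with E selectivity, and the neutral medium avoids the hydroxide of an acetone aldol, which would endanger the aryl silyl ether and permit double condensation.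

Step 7
Reactants: 12 (E)-4-[5-prenyl-6-(TIPS-oxy)-1-benzofuran-2-yl]but-3-en-2-one
Product: 14 (E)-1-diazo-4-[5-prenyl-6-(TIPS-oxy)-1-benzofuran-2-yl]but-3-en-2-one, via trifluoroacetyl diketone 13 (not isolated)
Conditions: LiHMDS, THF, −78 °C; CF3CO2CH2CF3, −78 °C; dilute HCl quench; then MsN3, Et3N, H2O (1 equiv), MeCN, rt
Reagents that add atoms: methanesulfonyl azide, CS(=O)(=O)N=[N+]=[N-]; 2,2,2-trifluoroethyl trifluoroacetate, O=C(OCC(F)(F)F)C(F)(F)F (its CF3CO group is carried in 13 only)
Why: In this detrifluoroacetylative diazo transfer (a Regitz-type transfer to an activated ketone) the methyl group, the only enolisable site, is trifluoroacetylated and then takes N2 from the sulfonyl azide with loss of the activating group, which avoids the pyrazoline formation that plagues enoyl chloride plus diazomethane.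

Step 8
Reactants: 15 ethynyltrimethylsilane; 16 prenyl bromide (1-bromo-3-methylbut-2-ene)
Product: 18 trimethyl(5-methylhex-4-en-1-yn-1-yl)silane, via alkynylmagnesium bromide 17 (not isolated)
Conditions: EtMgBr, THF, 0 → 40 °C; then CuBr·SMe2 (5 mol %), 16, 0 °C → rt
Reagents that add atoms: ethylmagnesium bromide, CC[Mg]Br (its MgBr is carried in 17 only)
Why: Copper-catalysed SN2 coupling of an alkynyl Grignard reagent with a primary allylic bromide should give the skipped enyne by attack at the unhindered CH2, and the silyl cap excludes double alkylation.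

Step 9
Reactants: 18 trimethyl(5-methylhex-4-en-1-yn-1-yl)silane
Product: 19 5-methylhex-4-en-1-yne
Conditions: K2CO3 (cat.), MeOH, rt; pentane extraction, careful distillation
Reagents that add atoms: none
Why: Carbonate-catalysed methanolysis of the C(sp)–Si bond (protodesilylation) is mild enough not to move the skipped enyne into conjugation.

Step 10
Reactants: 19 5-methylhex-4-en-1-yne
Product: 22 triisopropyl[(5-methylhex-4-en-1-yn-1-yl)oxy]silane, via lithium acetylide 20 (not isolated), via lithium ynolate 21 (not isolated)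
Conditions: n-BuLi, THF, −78 °C; LiOOt-Bu (from anhydrous t-BuOOH, LiHMDS, THF, −78 °C), → 0 °C; TIPSOTf, −78 → 0 °C
Reagents that add atoms: tert-butyl hydroperoxide, CC(C)(C)OO; triisopropylsilyl triflate, CC(C)[Si](OS(=O)(=O)C(F)(F)F)(C(C)C)C(C)C; n-butyllithium, CCCC[Li] (its Li is carried in 20 and 21 only)
Why: Electrophilic oxygenation of a lithium acetylide with lithium tert-butyl peroxide gives the ynolate, which the bulky, hard silyl triflate should capture on oxygen (ynolate O-silylation) rather than on carbon.

Step 11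
Reactants: 14 (E)-1-diazo-4-[5-prenyl-6-(TIPS-oxy)-1-benzofuran-2-yl]but-3-en-2-one; 22 triisopropyl[(5-methylhex-4-en-1-yn-1-yl)oxy]silane
Product: 26 2-[2-hydroxy-3-prenyl-4-(TIPS-oxy)phenyl]-5-prenyl-6-(TIPS-oxy)-1-benzofuran, via vinylketene 23 (not isolated), via vinylcyclobutenone 24 (not isolated), via dienylketene 25 (not isolated)
Conditions: 22 (1.5 equiv), hν (450 W medium-pressure Hg lamp, Pyrex), ClCH2CH2Cl, 20 °C; then toluene, 110 °C
Reagents that add atoms: none
Why: Light expels N2 from 14 and the alkenyl group migrates from the carbonyl carbon (future C2') to the diazo carbon (future C5'), a Wolff rearrangement that makes C5'–C6' and gives vinylketene 23, whose C5'=C2' bond adds across the electron-rich alkyne 22 in a [2+2] cycloaddition (C2'–C3' and C4'–C5') to give the four-membered ring of 24. Ring strain then drives a reversible conrotatory 4π opening of 24 (C2'–C5' breaks) to dienylketene 25, and the isomer whose alkenyl arm points toward the ketene is drained by a disrotatory 6π electrocyclisation (C1'–C2'), the closure mode of the one ring that remains, before the cyclohexadienone tautomerises to the phenol. The closest known reaction type is the photochemical diazoketone variant of the vinylketene–alkyne aromatic annulation, which is established for alkenyl and hetaryl diazoketones in combination with triisopropylsiloxyalkynes. No stereocentre is created, since C4 of 24 is formed racemic and becomes the sp2 carbon C5'. The step needs regiocontrol in the [2+2] event, and the oxygen donor of 22 supplies it by making the prenyl-bearing alkyne carbon the nucleophile that attacks the ketene carbonyl carbon, so that the ketene oxygen ends as free O2'–H, the alkyne oxygen as O4'–TIPS and the prenyl group on C3' between them. It also needs chemoselectivity, which rests on the siloxyalkyne being a far better ketenophile than the trisubstituted alkenes and on the E alkene of 14 keeping the ketene carbon out of reach of benzofuran C3.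

Step 12
Reactants: 26 2-[2-hydroxy-3-prenyl-4-(TIPS-oxy)phenyl]-5-prenyl-6-(TIPS-oxy)-1-benzofuran
Product: 28 2-[2,2-dimethyl-5-(TIPS-oxy)-2H-chromen-8-yl]-5-prenyl-6-(TIPS-oxy)-1-benzofuran, via ortho-quinone methide 27 (not isolated)
Conditions: DDQ (1.1 equiv), toluene, 80 °C
Reagents that add atoms: none
Why: In this DDQ oxidative cyclisation of an ortho-prenylphenol, hydride abstraction from the C3' benzylic–allylic CH2 with loss of the O2'–H proton gives the quinone methide, which closes by oxa-6π electrocyclisation to the 2,2-dimethyl-2H-pyran, whereas the C5 prenyl group sits beside a silyl ether and has no phenol through which to reach a quinone methide.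

Step 13
Reactants: 28 2-[2,2-dimethyl-5-(TIPS-oxy)-2H-chromen-8-yl]-5-prenyl-6-(TIPS-oxy)-1-benzofuran
Product: 29 kanzonol V
Conditions: TBAF (2.5 equiv), AcOH (2.5 equiv), THF, 0 °C → rt
Reagents that add atoms: none
Why: Fluoride-induced cleavage of both aryl silyl ethers, buffered with acetic acid so that the electron-rich phenoxides stay protonated, should leave the chromene, prenyl and benzofuran units untouched.

Compound list

1 | 5-bromo-2-hydroxy-4-methoxybenzaldehyde | O=Cc1cc(Br)c(OC)cc1O | starting material
2 | ethyl bromoacetate | CCOC(=O)CBr | starting material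
3 | ethyl 2-(4-bromo-2-formyl-5-methoxyphenoxy)acetate (not isolated) | CCOC(=O)COc1cc(OC)c(Br)cc1C=O | intermediate
4 | ethyl 5-bromo-6-methoxy-1-benzofuran-2-carboxylate | CCOC(=O)c1cc2cc(Br)c(OC)cc2o1 | intermediate
5 | ethyl 5-bromo-6-hydroxy-1-benzofuran-2-carboxylate | CCOC(=O)c1cc2cc(Br)c(O)cc2o1 | intermediate
6 | ethyl 5-bromo-6-(TIPS-oxy)-1-benzofuran-2-carboxylate | CCOC(=O)c1cc2cc(Br)c(O[Si](C(C)C)(C(C)C)C(C)C)cc2o1 | intermediate
7 | tributyl(3-methylbut-2-en-1-yl)stannane | CCCC[Sn](CCCC)(CCCC)CC=C(C)C | starting material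
8 | ethyl 5-prenyl-6-(TIPS-oxy)-1-benzofuran-2-carboxylate | CCOC(=O)c1cc2cc(CC=C(C)C)c(O[Si](C(C)C)(C(C)C)C(C)C)cc2o1 | intermediate
9 | [5-prenyl-6-(TIPS-oxy)-1-benzofuran-2-yl]methanol | OCc1cc2cc(CC=C(C)C)c(O[Si](C(C)C)(C(C)C)C(C)C)cc2o1 | intermediate
10 | 1-(triphenyl-λ5-phosphanylidene)propan-2-one | CC(=O)C=P(c1ccccc1)(c1ccccc1)c1ccccc1 | starting material
11 | 5-prenyl-6-(TIPS-oxy)-1-benzofuran-2-carbaldehyde (not isolated) | O=Cc1cc2cc(CC=C(C)C)c(O[Si](C(C)C)(C(C)C)C(C)C)cc2o1 | intermediate
12 | (E)-4-[5-prenyl-6-(TIPS-oxy)-1-benzofuran-2-yl]but-3-en-2-one | CC(=O)/C=C/c1cc2cc(CC=C(C)C)c(O[Si](C(C)C)(C(C)C)C(C)C)cc2o1 | intermediate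
13 | (E)-1,1,1-trifluoro-6-[5-prenyl-6-(TIPS-oxy)-1-benzofuran-2-yl]hex-5-ene-2,4-dione (not isolated) | O=C(CC(=O)/C=C/c1cc2cc(CC=C(C)C)c(O[Si](C(C)C)(C(C)C)C(C)C)cc2o1)C(F)(F)F | intermediate
14 | (E)-1-diazo-4-[5-prenyl-6-(TIPS-oxy)-1-benzofuran-2-yl]but-3-en-2-one | CC(C)=CCc1cc2cc(/C=C/C(=O)C=[N+]=[N-])oc2cc1O[Si](C(C)C)(C(C)C)C(C)C | intermediate
15 | ethynyltrimethylsilane | C#C[Si](C)(C)C | starting material
16 | prenyl bromide (1-bromo-3-methylbut-2-ene) | CC(C)=CCBr | starting material
17 | [(trimethylsilyl)ethynyl]magnesium bromide (not isolated) | C[Si](C)(C)C#C[Mg]Br | intermediate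
18 | trimethyl(5-methylhex-4-en-1-yn-1-yl)silane | CC(C)=CCC#C[Si](C)(C)C | intermediate
19 | 5-methylhex-4-en-1-yne | CC(C)=CCC#C | intermediate
20 | (5-methylhex-4-en-1-yn-1-yl)lithium (not isolated) | CC(C)=CCC#C[Li] | intermediate
21 | lithium 5-methylhex-4-en-1-yn-1-olate (not isolated) | CC(C)=CCC#CO[Li] | intermediate
22 | triisopropyl[(5-methylhex-4-en-1-yn-1-yl)oxy]silane | CC(C)=CCC#CO[Si](C(C)C)(C(C)C)C(C)C | intermediate
23 | (E)-4-[5-prenyl-6-(TIPS-oxy)-1-benzofuran-2-yl]buta-1,3-dien-1-one, the vinylketene (not isolated) | O=C=C/C=C/c1cc2cc(CC=C(C)C)c(O[Si](C(C)C)(C(C)C)C(C)C)cc2o1 | intermediate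
24 | racemic 2-prenyl-3-(TIPS-oxy)-4-{(E)-2-[5-prenyl-6-(TIPS-oxy)-1-benzofuran-2-yl]ethenyl}cyclobut-2-en-1-one (not isolated) | O=C1C(CC=C(C)C)=C(O[Si](C(C)C)(C(C)C)C(C)C)C1/C=C/c3cc4cc(CC=C(C)C)c(O[Si](C(C)C)(C(C)C)C(C)C)cc4o3 | intermediate
25 | 2-prenyl-3-(TIPS-oxy)-6-[5-prenyl-6-(TIPS-oxy)-1-benzofuran-2-yl]hexa-1,3,5-trien-1-one, ketene carbon chain cis to the alkenyl arm on C3=C4, C5=C6 E (not isolated) | O=C=C(CC=C(C)C)/C(O[Si](C(C)C)(C(C)C)C(C)C)=C\C=C\c1cc2cc(CC=C(C)C)c(O[Si](C(C)C)(C(C)C)C(C)C)cc2o1 | intermediate
26 | 2-[2-hydroxy-3-prenyl-4-(TIPS-oxy)phenyl]-5-prenyl-6-(TIPS-oxy)-1-benzofuran | CC(C)=CCc1cc2cc(-c3ccc(O[Si](C(C)C)(C(C)C)C(C)C)c(CC=C(C)C)c3O)oc2cc1O[Si](C(C)C)(C(C)C)C(C)C | intermediate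
27 | 6-(3-methylbut-2-en-1-ylidene)-2-[5-prenyl-6-(TIPS-oxy)-1-benzofuran-2-yl]-5-(TIPS-oxy)cyclohexa-2,4-dien-1-one, the ortho-quinone methide (not isolated) | CC(C)=CC=C1C(=O)C(c2cc3cc(CC=C(C)C)c(O[Si](C(C)C)(C(C)C)C(C)C)cc3o2)=CC=C1O[Si](C(C)C)(C(C)C)C(C)C | intermediate
28 | 2-[2,2-dimethyl-5-(TIPS-oxy)-2H-chromen-8-yl]-5-prenyl-6-(TIPS-oxy)-1-benzofuran | CC(C)=CCc1cc2cc(-c3ccc(O[Si](C(C)C)(C(C)C)C(C)C)c4c3OC(C)(C)C=C4)oc2cc1O[Si](C(C)C)(C(C)C)C(C)C | intermediate
29 | kanzonol V, 8-[6-hydroxy-5-(3-methylbut-2-en-1-yl)-1-benzofuran-2-yl]-2,2-dimethyl-2H-chromen-5-ol (achiral) | CC(C)=CCc1cc2cc(-c3ccc(O)c4c3OC(C)(C)C=C4)oc2cc1O | target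

Total step count: 13. Longest linear sequence: 10 (steps 1–7, then 11–13). The alkyne branch (steps 8–10) joins at step 11.

Steps most likely to fail

1. Step 11.
- Risk: light may isomerise the E alkene of the enone or of the vinylketene, after which the ketene carbon can close onto benzofuran C3.
- Risk: the strongly absorbing 2-arylbenzofuran may screen the lamp as it builds up, so that conversion stalls.
- Risk: the newly formed phenol may be acylated by unconsumed ketene.
- Fallback: the ketene is made in the dark by dehydrochlorination instead of by Wolff rearrangement. The fallback sets out from alcohol 9, which with MnO2 alone gives aldehyde 11 in isolated form. Wittig olefination of 11 with the ylide from (2-carboxyethyl)triphenylphosphonium bromide (NaHMDS, THF) should give (E)-4-[5-prenyl-6-(TIPS-oxy)-1-benzofuran-2-yl]but-3-enoic acid F1. 1-Chloro-N,N,2-trimethylpropenylamine then converts it under neutral conditions into (E)-4-[5-prenyl-6-(TIPS-oxy)-1-benzofuran-2-yl]but-3-enoyl chloride F2. Slow addition of F2 to Et3N and 22 in toluene at 80–110 °C removes HCl and gives the same vinylketene 23. This passes through 24 and 25 and comes back to the route at 26.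

2. Step 12.
- Risk: hydride abstraction may also occur at the C5 benzylic–allylic CH2, which is activated by the ortho silyloxy group and the para ring oxygen.
- Risk: the electron-rich arylbenzofuran may be over-oxidised.
- Fallback: the pyran is closed by an electrophile and the alkene is installed by syn elimination, with no hydride abstraction. The fallback sets out from 26. N-(Phenylselanyl)phthalimide with catalytic camphorsulfonic acid (CH2Cl2, −78 → 0 °C) activates the alkenes reversibly, and only the C3' prenyl group has an internal nucleophile. A 6-endo selenoetherification at the tertiary carbon should therefore give racemic 2,2-dimethyl-3-(phenylselanyl)-8-[5-prenyl-6-(TIPS-oxy)-1-benzofuran-2-yl]-5-(TIPS-oxy)chromane F3. mCPBA (1 equiv, −78 °C) gives the corresponding selenoxide F4. On warming with i-Pr2NH, F4 undergoes syn elimination toward C4, and the fallback comes back to the route at 28.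

3. Step 10.
- Risk: metalation may compete at the doubly activated CH2 between alkyne and alkene.
- Risk: oxygen transfer from the peroxide may be incomplete.
- Risk: the ynolate may be silylated on carbon to a silylketene.
- Risk: the volatile alkyne may be lost on handling.
- Fallback: the ynolate is built by one-carbon homologation of an ester, with no acetylide oxidation. The fallback sets out from prenyl bromide 16, which is ethoxycarbonylated (CO, EtOH, cat. PdCl2(PPh3)2, K2CO3) to ethyl 4-methylpent-3-enoate F5, a compound that can also be bought. F5 is added to LiCHBr2 (CH2Br2, LiTMP, THF, −78 °C), and LiHMDS turns the adduct into lithium 1,1-dibromo-5-methylhexa-1,4-dien-2-olate F6. n-BuLi then triggers bromine–lithium exchange and a 1,2-shift of the prenyl group (Kowalski ester homologation). The fallback comes back to the route at ynolate 21, which is silylated with TIPSOTf as in step 10 to give 22.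

Further compounds

F1 | step 11 | (E)-4-[5-prenyl-6-(TIPS-oxy)-1-benzofuran-2-yl]but-3-enoic acid | OC(=O)C/C=C/c1cc2cc(CC=C(C)C)c(O[Si](C(C)C)(C(C)C)C(C)C)cc2o1
F2 | step 11 | (E)-4-[5-prenyl-6-(TIPS-oxy)-1-benzofuran-2-yl]but-3-enoyl chloride | ClC(=O)C/C=C/c1cc2cc(CC=C(C)C)c(O[Si](C(C)C)(C(C)C)C(C)C)cc2o1
F3 | step 12 | racemic 2,2-dimethyl-3-(phenylselanyl)-8-[5-prenyl-6-(TIPS-oxy)-1-benzofuran-2-yl]-5-(TIPS-oxy)chromane | CC(C)=CCc1cc2cc(-c3ccc(O[Si](C(C)C)(C(C)C)C(C)C)c4c3OC(C)(C)C([Se]c5ccccc5)C4)oc2cc1O[Si](C(C)C)(C(C)C)C(C)C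
F4 | step 12 | selenoxide of F3 (mixture of stereoisomers) | CC(C)=CCc1cc2cc(-c3ccc(O[Si](C(C)C)(C(C)C)C(C)C)c4c3OC(C)(C)C([Se](=O)c5ccccc5)C4)oc2cc1O[Si](C(C)C)(C(C)C)C(C)C
F5 | step 10 | ethyl 4-methylpent-3-enoate | CCOC(=O)CC=C(C)C
F6 | step 10 | lithium 1,1-dibromo-5-methylhexa-1,4-dien-2-olate | [Li]OC(CC=C(C)C)=C(Br)Br
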